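**Retrosynthetic overview**

1. The last operations are global MOM removal and, before it, enantioselective 1,4-hydride addition to a flavone. C2 is kept trigonal through every basic step because a 2-arylchroman-4-one racemises under base by E1cB ring opening.
2. The key disconnection cuts C3–C4 and O1–C8a of ring C together. The lithium enolate of the ring B methyl ketone (O1–C2–C3) is joined to a 2-fluoroaroyl fluoride of ring A (C4–C4a–C8a) in one flask.
3. The feature that allows this: the C4 carbonyl on C4a is ortho to C8a, so a fluorine on C8a can be displaced ipso, and it is 1,3 to O1 across C3–C2, so the diketonate oxygen closes a six-membered ring on C8a.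
4. Rings A and B are bought as arenes. Ring C is the only ring formed (step 8), and its C2=C3 bond is reduced last to set C2.
5. The ring B ketone comes from acetovanillone (iodination, MOM, Stille prenylation); the ring A acyl fluoride comes from 5-fluororesorcinol (formylation, MOM, oxidation, fluorination).

Key step: step 8

Assumption: the (S)-antipode of DTBM-SEGPHOS is taken as the one whose copper hydride adds to the Re face of C2 (giving 2S); if a first run shows the opposite sense, the (R)-ligand is used with no other change.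

**Route**

Step 1
Reactants: 1 acetovanillone, 1-(4-hydroxy-3-methoxyphenyl)ethan-1-one
Product: 2 1-(4-hydroxy-3-iodo-5-methoxyphenyl)ethan-1-one
Conditions: N-iodosuccinimide, TsOH·H2O (cat.), MeCN, 0 °C to rt
Reagents that add atoms: N-iodosuccinimide, O=C1CCC(=O)N1I
Why: Electrophilic aromatic iodination should go to C5, the only position ortho to the phenol and meta to the deactivating acetyl group.

Step 2
Reactants: 2 1-(4-hydroxy-3-iodo-5-methoxyphenyl)ethan-1-one
Product: 3 1-[3-iodo-5-methoxy-4-(methoxymethoxy)phenyl]ethan-1-one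
Conditions: MOMCl, K2CO3, acetone, 50 °C
Reagents that add atoms: chloromethyl methyl ether, COCCl
Why: Williamson-type O-alkylation of the phenoxide by the α-chloro ether masks the acidic OH before the cross-coupling and enolate chemistry.

Step 3
Reactants: 3 1-[3-iodo-5-methoxy-4-(methoxymethoxy)phenyl]ethan-1-one
Product: 4 1-[3-methoxy-4-(methoxymethoxy)-5-(3-methylbut-2-en-1-yl)phenyl]ethan-1-one
Conditions: tributyl(3-methylbut-2-en-1-yl)stannane, Pd(PPh3)4 (5 mol%), DMF, 90 °C
Reagents that add atoms: tributyl(3-methylbut-2-en-1-yl)stannane, CCCC[Sn](CCCC)(CCCC)CC=C(C)C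
Why: Stille cross-coupling (oxidative addition of zerovalent palladium into the aryl–iodine bond, then transfer of the prenyl group from tin through its CH2 terminus) should give the linear prenyl arene while ketone and acetal stay untouched.

Step 4
Reactants: 5 5-fluorobenzene-1,3-diol
Product: 7 2-fluoro-4,6-dihydroxybenzaldehyde, via aryl iminium chloride 6 (not isolated)
Conditions: POCl3, DMF, MeCN, −15 °C to rt; then H2O, 50 °C
Reagents that add atoms: N,N-dimethylformamide, CN(C)C=O; water, O
Why: Vilsmeier–Haack formylation should attack para to one OH and ortho to the other (next to fluorine) rather than the hindered carbon between the two OH groups, as resorcinol and orcinol do, and the iminium salt is then hydrolysed to the aldehyde.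

Step 5
Reactants: 7 2-fluoro-4,6-dihydroxybenzaldehyde
Product: 8 2-fluoro-4,6-bis(methoxymethoxy)benzaldehyde
Conditions: NaH, MOMCl, DMF, 0 °C to rt
Reagents that add atoms: chloromethyl methyl ether, COCCl
Why: Double O-alkylation through the sodium phenoxides, with NaH chosen so that the hydrogen-bonded OH ortho to the formyl group is etherified as well.

Step 6
Reactants: 8 2-fluoro-4,6-bis(methoxymethoxy)benzaldehyde
Product: 9 2-fluoro-4,6-bis(methoxymethoxy)benzoic acid
Conditions: NaClO2, NaH2PO4, 2-methylbut-2-ene, t-BuOH/H2O, rt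
Reagents that add atoms: sodium chlorite, [Na+].[O-]Cl=O
Why: Pinnick oxidation works at about pH 4, where aryl MOM ethers should survive, and 2-methylbut-2-ene removes HOCl before it can chlorinate the electron-rich ring.

Step 7
Reactants: 9 2-fluoro-4,6-bis(methoxymethoxy)benzoic acid
Product: 10 2-fluoro-4,6-bis(methoxymethoxy)benzoyl fluoride
Conditions: cyanuric fluoride, pyridine, CH2Cl2, −10 °C to rt
Reagents that add atoms: cyanuric fluoride, Fc1nc(F)nc(F)n1
Why: Deoxyfluorination of the acid (acyl transfer to the triazine, then fluoride return) gives an acyl fluoride, preferred to the chloride because it forms under base and should not ionise the ortho MOM ether.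

Step 8
Reactants: 4 1-[3-methoxy-4-(methoxymethoxy)-5-(3-methylbut-2-en-1-yl)phenyl]ethan-1-one; 10 2-fluoro-4,6-bis(methoxymethoxy)benzoyl fluoride
Product: 13 2-[3-methoxy-4-(methoxymethoxy)-5-(3-methylbut-2-en-1-yl)phenyl]-5,7-bis(methoxymethoxy)-4H-chromen-4-one, via lithium enolate 11 (not isolated), via lithium 1,3-diketonate 12 (not isolated)
Conditions: 4, LiN(SiMe3)2 (2.2 equiv), THF, −78 °C; 10, −78 to 0 °C; then DMF added, 90 °C, same flask
Reagents that add atoms: none
Why: The kinetic lithium enolate 11 attacks the acyl fluoride at carbon (Claisen-type C-acylation, forming C3–C4), and the second equivalent of amide base converts the 1,3-diketone at once into the chelated Z-diketonate 12, which protects it from further acylation and from retro-Claisen cleavage. On warming in DMF the enolate oxygen on C2 (the future O1) adds to C8a, the fluorine-bearing carbon ortho to the C4 carbonyl, and fluoride leaves the Meisenheimer anion (addition–elimination, SNAr), forming O1–C8a and completing ring C as the 4-pyranone. The closest known reaction type is the one-pot enolate aroylation and cyclodehydrofluorination of methyl ketones with 2-fluorobenzoyl halides that gives chromones and flavones. Ring C closes by six-membered O-attack at C8a (6-endo-trig onto the C8a=C4a–C4=O vinylogous acyl unit), while C-attack from C3 would need a four-membered ring and should not compete. No stereocentre is made, since C2 is left trigonal on purpose so that the basic conditions have nothing to racemise. The selectivities needed are C- over O-acylation, secured by the lithium counter-ion in THF and the irreversible deprotonation of the diketone, and substitution at C8a only, secured by the single ring fluorine, its ortho relation to the C4 ketone, and the meta placement of both MOM-oxy groups, which therefore do not donate into the site of attack.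

Step 9
Reactants: 13 2-[3-methoxy-4-(methoxymethoxy)-5-(3-methylbut-2-en-1-yl)phenyl]-5,7-bis(methoxymethoxy)-4H-chromen-4-one
Product: 15 (2S)-2-[3-methoxy-4-(methoxymethoxy)-5-(3-methylbut-2-en-1-yl)phenyl]-5,7-bis(methoxymethoxy)-2,3-dihydro-4H-chromen-4-one, via silyl enol ether 14 (not isolated)
Conditions: Cu(OAc)2·H2O (5 mol%), (S)-DTBM-SEGPHOS (5.5 mol%), HSiMe(OEt)2, toluene, 0 °C to rt; then AcOH, THF/H2O, 0 °C
Reagents that add atoms: none
Why: Asymmetric CuH conjugate reduction of a 2-substituted chromone, in which the chiral bisphosphine selects the Re face of C2 for hydride delivery to set the 2S centre, and the copper enolate is trapped as silyl enol ether 14, which shields C4 from over-reduction and is hydrolysed under weakly acidic, non-epimerising conditions.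

Step 10
Reactants: 15 (2S)-2-[3-methoxy-4-(methoxymethoxy)-5-(3-methylbut-2-en-1-yl)phenyl]-5,7-bis(methoxymethoxy)-2,3-dihydro-4H-chromen-4-one
Product: 16 (2S)-5,7-dihydroxy-2-[4-hydroxy-3-methoxy-5-(3-methylbut-2-en-1-yl)phenyl]-2,3-dihydro-4H-chromen-4-one
Conditions: HCl (3 M aq), MeOH, 45 °C
Reagents that add atoms: none
Why: Acid-catalysed transacetalisation of the three MOM ethers to methanol should free the phenols while the aryl methyl ether, the trisubstituted prenyl alkene and the C2 centre (no base, so no E1cB ring opening) persist.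

**Compound list**

1 | acetovanillone, 1-(4-hydroxy-3-methoxyphenyl)ethan-1-one | CC(=O)c1ccc(O)c(OC)c1 | starting material
2 | 1-(4-hydroxy-3-iodo-5-methoxyphenyl)ethan-1-one | CC(=O)c1cc(I)c(O)c(OC)c1 | intermediate
3 | 1-[3-iodo-5-methoxy-4-(methoxymethoxy)phenyl]ethan-1-one | CC(=O)c1cc(I)c(OCOC)c(OC)c1 | intermediate
4 | 1-[3-methoxy-4-(methoxymethoxy)-5-(3-methylbut-2-en-1-yl)phenyl]ethan-1-one | CC(=O)c1cc(CC=C(C)C)c(OCOC)c(OC)c1 | intermediate
5 | 5-fluorobenzene-1,3-diol (5-fluororesorcinol) | Oc1cc(O)cc(F)c1 | starting material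
6 | [(2-fluoro-4,6-dihydroxyphenyl)methylidene]dimethylazanium chloride (aryl iminium chloride, not isolated) | C[N+](C)=Cc1c(F)cc(O)cc1O.[Cl-] | intermediate
7 | 2-fluoro-4,6-dihydroxybenzaldehyde | O=Cc1c(F)cc(O)cc1O | intermediate
8 | 2-fluoro-4,6-bis(methoxymethoxy)benzaldehyde | O=Cc1c(F)cc(OCOC)cc1OCOC | intermediate
9 | 2-fluoro-4,6-bis(methoxymethoxy)benzoic acid | OC(=O)c1c(F)cc(OCOC)cc1OCOC | intermediate
10 | 2-fluoro-4,6-bis(methoxymethoxy)benzoyl fluoride | O=C(F)c1c(F)cc(OCOC)cc1OCOC | intermediate
11 | lithium 1-[3-methoxy-4-(methoxymethoxy)-5-(3-methylbut-2-en-1-yl)phenyl]ethen-1-olate (lithium enolate, not isolated) | [Li+].[O-]C(=C)c1cc(CC=C(C)C)c(OCOC)c(OC)c1 | intermediate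
12 | lithium (Z)-3-[2-fluoro-4,6-bis(methoxymethoxy)phenyl]-1-[3-methoxy-4-(methoxymethoxy)-5-(3-methylbut-2-en-1-yl)phenyl]-3-oxoprop-1-en-1-olate (lithium 1,3-diketonate, not isolated) | [Li+].COCOc1cc(F)c(C(=O)/C=C(\[O-])c2cc(CC=C(C)C)c(OCOC)c(OC)c2)c(OCOC)c1 | intermediate
13 | 2-[3-methoxy-4-(methoxymethoxy)-5-(3-methylbut-2-en-1-yl)phenyl]-5,7-bis(methoxymethoxy)-4H-chromen-4-one | O=c1cc(-c2cc(CC=C(C)C)c(OCOC)c(OC)c2)oc2cc(OCOC)cc(OCOC)c12 | intermediate
14 | (2S)-4-{[diethoxy(methyl)silyl]oxy}-2-[3-methoxy-4-(methoxymethoxy)-5-(3-methylbut-2-en-1-yl)phenyl]-5,7-bis(methoxymethoxy)-2H-chromene (silyl enol ether, not isolated) | COc1cc([C@@H]2C=C(O[Si](C)(OCC)OCC)c3c(OCOC)cc(OCOC)cc3O2)cc(CC=C(C)C)c1OCOC | intermediate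
15 | (2S)-2-[3-methoxy-4-(methoxymethoxy)-5-(3-methylbut-2-en-1-yl)phenyl]-5,7-bis(methoxymethoxy)-2,3-dihydro-4H-chromen-4-one | COc1cc([C@@H]2CC(=O)c3c(OCOC)cc(OCOC)cc3O2)cc(CC=C(C)C)c1OCOC | intermediate
16 | (2S)-5,7-dihydroxy-2-[4-hydroxy-3-methoxy-5-(3-methylbut-2-en-1-yl)phenyl]-2,3-dihydro-4H-chromen-4-one | COc1cc([C@@H]2CC(=O)c3c(O)cc(O)cc3O2)cc(CC=C(C)C)c1O | target

**Step count and risks**

Total step count: 10. Longest linear sequence: 7 steps (5 to 16, steps 4 to 10).

Steps most likely to fail:

1. Step 9. What may go wrong: poor facial discrimination and slow hydrocupration at C2 of an electron-rich, 5-alkoxy-substituted flavone, and over-reduction at C4 if ketone is released in the flask. The fallback sets out from 13 and comes back at 15. The flavone is reduced without stereocontrol by conjugate hydride addition (LiBH(s-Bu)3, THF, −78 °C) to the racemic flavanone F1. This is resolved kinetically by Noyori–Ikariya transfer hydrogenation (RuCl(p-cymene)[(R,R)-TsDPEN], HCO2H/Et3N, EtOAc, rt): the 2R ketone should be reduced to the cis (2R,4R)-flavan-4-ol F2 and separated, while the slow-reacting 2S ketone is recovered as 15. At most half of the material is carried on.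

2. Step 8. What may go wrong: O-acylation of the enolate or attack of the amide base on the acyl fluoride (the acyl carbon lies between F and OMOM), and sluggish ipso-substitution at C8a if the aroyl group is twisted out of conjugation. The fallback sets out from 4 and 8 and comes back at 13. The C3–C4 bond is made at the aldehyde oxidation level by aldol addition of the lithium enolate of 4 (LiN(i-Pr)2, THF, −78 °C) to aldehyde 8, giving the β-hydroxy ketone F3. Dess–Martin oxidation gives the free 1,3-diketone F4, and ring C is then closed in a separate operation under more forcing SNAr conditions (Cs2CO3, DMSO, 100 °C) to 13.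

3. Step 3. What may go wrong: allylic transposition during transmetalation (coupling through the tertiary carbon to the 1,1-dimethylallyl isomer), alkene isomerisation and protodestannylation. The fallback sets out from 1 and comes back at 4, delivering the prenyl group by an aromatic Claisen rearrangement. Acetovanillone 1 is O-alkylated with 3-chloro-3-methylbut-1-yne (CuCl2·2H2O cat., DBU, MeCN, 0 °C) to the aryl 1,1-dimethylpropargyl ether F5. Semihydrogenation (H2, Pd on CaCO3 poisoned with Pb(OAc)2, quinoline, EtOAc) gives the aryl 1,1-dimethylallyl ether F6. Heating (PhNEt2, 130 °C) should move the inverted allyl unit by a [3,3] shift to the free ortho carbon, giving 5-prenylacetovanillone F7, and MOM protection as in step 2 gives 4.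

Further compounds
F1 | step 9 | racemic 2-[3-methoxy-4-(methoxymethoxy)-5-(3-methylbut-2-en-1-yl)phenyl]-5,7-bis(methoxymethoxy)-2,3-dihydro-4H-chromen-4-one | COc1cc(C2CC(=O)c3c(OCOC)cc(OCOC)cc3O2)cc(CC=C(C)C)c1OCOC
F2 | step 9 | (2R,4R)-2-[3-methoxy-4-(methoxymethoxy)-5-(3-methylbut-2-en-1-yl)phenyl]-5,7-bis(methoxymethoxy)-3,4-dihydro-2H-chromen-4-ol | COc1cc([C@H]2C[C@@H](O)c3c(OCOC)cc(OCOC)cc3O2)cc(CC=C(C)C)c1OCOC
F3 | step 8 | racemic 3-[2-fluoro-4,6-bis(methoxymethoxy)phenyl]-3-hydroxy-1-[3-methoxy-4-(methoxymethoxy)-5-(3-methylbut-2-en-1-yl)phenyl]propan-1-one | COCOc1cc(F)c(C(O)CC(=O)c2cc(CC=C(C)C)c(OCOC)c(OC)c2)c(OCOC)c1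
F4 | step 8 | 1-[2-fluoro-4,6-bis(methoxymethoxy)phenyl]-3-[3-methoxy-4-(methoxymethoxy)-5-(3-methylbut-2-en-1-yl)phenyl]propane-1,3-dione | COCOc1cc(F)c(C(=O)CC(=O)c2cc(CC=C(C)C)c(OCOC)c(OC)c2)c(OCOC)c1
F5 | step 3 | 1-{3-methoxy-4-[(2-methylbut-3-yn-2-yl)oxy]phenyl}ethan-1-one | CC(=O)c1ccc(OC(C)(C)C#C)c(OC)c1
F6 | step 3 | 1-{3-methoxy-4-[(2-methylbut-3-en-2-yl)oxy]phenyl}ethan-1-one | CC(=O)c1ccc(OC(C)(C)C=C)c(OC)c1
F7 | step 3 | 1-[4-hydroxy-3-methoxy-5-(3-methylbut-2-en-1-yl)phenyl]ethan-1-one | CC(=O)c1cc(CC=C(C)C)c(O)c(OC)c1
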